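## The problem

Artoindonesianin Q (15) is a flavone whose pyranone ring (ring C) is fully substituted: O1, C2 carrying the 2,5-dihydroxy-4-methoxyphenyl ring B, C3 carrying a prenyl group, and the C4 carbonyl fused through C4a/C8a to ring A (5-OH, 7-OMe). It has no stereocentre, and the prenyl alkene ends in two methyl groups, so nothing has to be controlled in space; the difficulties are regiochemistry and chemoselectivity. Two sets of oxygens must be told apart: O5 (free, chelated to the C4 carbonyl) against O7 (methylated) in ring A, and O2'/O5' (free) against O4' (methylated) in ring B. C3 is the most crowded carbon, wedged between the carbonyl and an ortho-substituted aryl group, and its carbon–carbon bond to the prenyl group has to be made without touching the nucleophilic positions C6 and C8. Three features will not stand rough treatment: the trisubstituted prenyl alkene (protic and Lewis acids, electrophilic carbenes, hydrogenation), the methoxyhydroquinone of ring B (air oxidation to the quinone, fastest in base), and the pair 2'-OH/C3-prenyl, which is disposed to oxidative cyclisation; free hydroquinone and prenyl should therefore meet only in the last step. The enabling feature is the position of C3: it lies between C2 (bound to O1 and ring B) and C4 (the carbonyl carbon bound to C4a). If C3 is removed and C2 joined to C4, what remains is the enol double bond of a 2-aryl-1-benzofuran-3-ol, so ring C can be grown from a five-membered ring by inserting one carbon that arrives with a halogen handle for the prenyl group.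

## Retrosynthesis

Flavone numbering is used for 12, 14 and 15. In the benzofuran series (4–8), benzofuran C2, C3, C3a, C4, C6 and C7a become flavone C2, C4, C4a, C5, C7 and C8a.

15 ⇒ 14. The three O–CH2OMe bonds at O5, O2' and O5' are cut, so all three free hydroxyls of 15 are methoxymethyl (MOM) ethers in 14. One acetal type for all three allows a single mild final operation that a prenyl group tolerates. A methyl ether at O5 would be shorter to reach, but its removal needs a strong Lewis acid next to the prenyl alkene; benzyl ethers are excluded because hydrogenolysis would reduce the alkene. The forward step asks only for dilute acid and exclusion of air.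

14 ⇒ 12 + 13. The C3–C1'' bond is cut, giving the 3-bromoflavone 12 and the prenylstannane 13. The prenyl group enters after the ring expansion because its electron-rich alkene would compete for the carbene. The bromine on C3 costs nothing, since the ring expansion leaves it there. The forward reaction is a Stille coupling at a hindered α-bromo enone and must transfer the allylic group without transposition.

12 ⇒ 8 + 9. C2–C3 and C3–C4 are cut and C3 is removed as a CBr2 unit supplied by bromoform (9); the rest of ring C recloses as the C2=C3 enol ether of the 3-silyloxybenzofuran 8. Compared with cutting O1–C2/C4–C4a or building one of the benzene rings, this cut leaves ring A, O1 and the carbonyl carbon together in a simple benzofuranone and delivers C3 already functionalised. The forward step needs a carbene that selects the enol double bond over two electron-rich arenes, and a cyclopropane that opens at the ring-fusion bond.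

8 ⇒ 7. The O–Si bond is cut. Silylation turns the air-sensitive ketone 7 into a storable aromatic enol ether, raises the nucleophilicity of C2=C3, and supplies the silicon that leaves oxygen at the end of the ring expansion. A neutral silyl ether is preferred over the free enolate, which could instead be alkylated by the carbene at C2.

7 ⇒ 6 + 3. The C2–C1' bond is cut, joining benzofuranone 6 and aryl bromide 3 by palladium-catalysed ketone α-arylation. Building the benzofuranone around ring B by acid-mediated acylation would not tolerate the MOM ethers. This is the convergent step of the route.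

3 ⇒ 2 ⇒ 1. The C–Br bond and two O–MOM bonds are cut back to 2-methoxyhydroquinone (1). Bromination must occur para to the methoxy group, the innate preference of this substitution pattern.

6 ⇒ 5 ⇒ 4. The O–MOM bond is cut, and the O4 methyl is restored to reach commercial 4,6-dimethoxybenzofuran-3(2H)-one (4). The chelation-controlled demethylation that distinguishes O5 from O7 is thereby moved to the first step, on a molecule with nothing else at risk.

## Roads not taken

Alternative 1: The cut is O1–C2 and C4–C4a, a [3+3] union of ring A with a three-carbon unit that already bears ring B and the prenyl group. Phloroglucinol A3 and ethyl 2-[2,5-bis(benzyloxy)-4-methoxybenzoyl]-5-methylhex-4-enoate A2 are heated without catalyst. A2 loses its ester alkoxy group as the alcohol and becomes an acylketene that acylates A3, and an ortho hydroxyl condenses with the aryl ketone to give 2-[2,5-bis(benzyloxy)-4-methoxyphenyl]-5,7-dihydroxy-3-(3-methylbut-2-enyl)chromen-4-one A1.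
- Merits: A3 is symmetrical, so ring closure has no regiochemical issue. The prenyl group is attached by simple enolate alkylation at an sp3 carbon, free of the allylic transposition risk of a Stille coupling. No tin is used, and the route is probably about two steps shorter.
- Weak points: acylketene formation needs temperatures near or above 200 °C, at which the prenylated ketoester A2 can react with itself (ene-type cyclisation of the enol onto the alkene). The hindered ortho-benzyloxy aryl ketone must then condense with a phenol, and coumarin-type closure competes. A1 still needs selective 7-O-methylation and removal of two benzyl ethers without hydrogen, which means a strong Lewis acid beside the prenyl group.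
- Comparison: this road is better in step count and avoids an untested core-forming step. The chosen plan sets against it that the prenyl group never sees more than Pd(PPh3)4 below 100 °C and dilute acid, and that its protecting groups leave in one mild step.

Alternative 2: The cut is C1'–C2' and C5'–C6', building ring B by cycloaddition. The dienophile is 2-ethynyl-5,7-dimethoxy-3-(3-methylbut-2-enyl)chromen-4-one A5 and the diene is tert-butyl[(4-methoxyfuran-2-yl)oxy]dimethylsilane A6. The furan A6 adds to the alkyne of A5 in a Diels–Alder reaction, the silyloxy-bearing C2 of A6 bonding to the inner alkyne carbon and C5 of A6 to the alkyne terminus. The oxanorbornadiene opens and tautomerises, giving after fluoride work-up 2-(2,5-dihydroxy-4-methoxyphenyl)-5,7-dimethoxy-3-(3-methylbut-2-enyl)chromen-4-one A4.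
- Merits: ring B arrives with all three oxygens correctly placed and needs no protecting group. The polarisation is matched, since the alkyne terminus of A5 is the electrophilic end of the chromone dienone and C5 of A6 is the nucleophilic diene terminus.
- Weak points: A5 is no simpler than 12; it needs a chromone with a leaving group at C2 and the prenyl group at C3, so the C3 problem is only moved earlier. A6 is not a stock reagent and has to be made and used as a moisture-sensitive silyl ketene acetal. Silyloxyfurans such as A6 usually react with electron-poor π systems as vinylogous ketene acetals in stepwise conjugate additions, so open-chain adducts are a likely diversion. A4 emerges as a free hydroquinone still carrying a methyl on O5, so a Lewis-acid demethylation must be run beside the prenyl group and an unprotected hydroquinone.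
- Comparison: this road is more convergent for ring B and A4 is one step from 15. The chosen plan sets against it that ring B comes from a commercial hydroquinone with regiochemistry fixed by one bromination, whereas A6 must first be prepared, and that the step forming ring C also solves the C3 substitution.

Alternative 3: The cut removes ring A, building it on a pyranone by Danheiser benzannulation. Photolysis of 6-(diazoacetyl)-2-[4-methoxy-2,5-bis(prop-2-enyloxy)phenyl]-3-(3-methylbut-2-enyl)pyran-4-one A8 gives, by Wolff rearrangement, a vinylketene that adds methoxyacetylene A9. The cyclobutenone opens and recloses onto the pyranone to give 5-hydroxy-7-methoxy-2-[4-methoxy-2,5-bis(prop-2-enyloxy)phenyl]-3-(3-methylbut-2-enyl)chromen-4-one A7.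
- Merits: this is the only plan in which the 5-OH/7-OMe difference is created by construction, with O5 free and O7 methylated. The allyl ethers of A7 can be removed with Pd(PPh3)4 (zerovalent palladium) without harming the prenyl group.
- Weak points: A8 is a fully substituted pyranone bearing prenyl, aryl and diazoketone groups, and needs a long linear sequence. The ketene and carbene intermediates have three alkenes in the same molecule to react with, and the pyranone chromophore has photochemistry of its own. A9 is volatile and unstable.
- Comparison: this road is better at oxygen differentiation. The chosen plan obtains the same differentiation by one demethylation of a commercial benzofuranone and reaches the ring-forming step in far fewer operations.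

Key step: step 7

Remark: 7 forms as a racemate at C2 (in equilibrium with its achiral enol) and 10 as a racemic cis-fused adduct. Both are erased on the way to 12, so their SMILES carry no configuration; the target has no stereocentre. Compounds 1, 4, 9 and 13 are taken as purchasable.

## Route

Step 1
Reactants: 1 2-methoxybenzene-1,4-diol (2-methoxyhydroquinone)
Product: 2 2-methoxy-1,4-bis(methoxymethoxy)benzene
Conditions: MOMCl, iPr2NEt, CH2Cl2, 0 °C → rt, Ar
Reagents that add atoms: chloromethyl methyl ether, COCCl
Why: O-alkylation of both phenols with a chloromethyl ether (MOM protection); the acetal is inert to base, to the palladium steps and to the carbene conditions, and leaves under dilute acid at the end.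

Step 2
Reactants: 2 2-methoxy-1,4-bis(methoxymethoxy)benzene
Product: 3 1-bromo-4-methoxy-2,5-bis(methoxymethoxy)benzene
Conditions: NBS, MeCN, 0 °C → rt
Reagents that add atoms: N-bromosuccinimide, O=C1CCC(=O)N1Br
Why: Electrophilic aromatic bromination; C5 of 2 is para to the methoxy group and ortho to a MOM ether, the only position activated by two donors that is not flanked on both sides, as in the bromination of 1,2,4-trialkoxybenzenes.

Step 3
Reactants: 4 4,6-dimethoxy-1-benzofuran-3(2H)-one
Product: 5 4-hydroxy-6-methoxy-1-benzofuran-3(2H)-one
Conditions: BCl3, CH2Cl2, −78 → 0 °C; then H2O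
Reagents that add atoms: none
Why: Chelation-controlled Lewis-acid ether cleavage: boron bridges the C3 carbonyl and the peri C4 methoxy oxygen in a six-membered chelate and chloride removes only that methyl, the C6 methoxy having no such assistance; done here on the bare building block, no such reagent is needed later.

Step 4
Reactants: 5 4-hydroxy-6-methoxy-1-benzofuran-3(2H)-one
Product: 6 6-methoxy-4-(methoxymethoxy)-1-benzofuran-3(2H)-one
Conditions: MOMCl, iPr2NEt, CH2Cl2, 0 °C → rt
Reagents that add atoms: chloromethyl methyl ether, COCCl
Why: MOM protection of the chelated phenol; the phenol is far more acidic than C2–H and the amine base does not enolise the ketone appreciably, so alkylation occurs at the phenol oxygen and not at C2 or the enol oxygen.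

Step 5
Reactants: 6 6-methoxy-4-(methoxymethoxy)-1-benzofuran-3(2H)-one; 3 1-bromo-4-methoxy-2,5-bis(methoxymethoxy)benzene
Product: 7 6-methoxy-4-(methoxymethoxy)-2-[4-methoxy-2,5-bis(methoxymethoxy)phenyl]-1-benzofuran-3(2H)-one (racemic)
Conditions: Pd2(dba)3 (cat.), XPhos, K3PO4, toluene, 90 °C, Ar
Reagents that add atoms: none
Why: Palladium-catalysed ketone α-arylation (Buchwald–Hartwig type): C2–H is acidic enough for K3PO4 because the enolate is an aromatic benzofuran-3-olate, the bulky biarylphosphine drives oxidative addition of the electron-rich bromide and reductive elimination, and the ortho MOM ether plus the quaternary centre a second arylation would create hold the reaction at monoarylation. The new C2 stereocentre is racemic and is erased in step 6; 7 is handled without air because 2-arylbenzofuranones autoxidise at C2.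

Step 6
Reactants: 7 6-methoxy-4-(methoxymethoxy)-2-[4-methoxy-2,5-bis(methoxymethoxy)phenyl]-1-benzofuran-3(2H)-one
Product: 8 tert-butyl({6-methoxy-4-(methoxymethoxy)-2-[4-methoxy-2,5-bis(methoxymethoxy)phenyl]-1-benzofuran-3-yl}oxy)dimethylsilane
Conditions: TBSOTf, Et3N (excess), CH2Cl2, 0 °C, Ar
Reagents that add atoms: tert-butyldimethylsilyl trifluoromethanesulfonate, CC(C)(C)[Si](C)(C)OS(=O)(=O)C(F)(F)F
Why: Enol silylation with a silyl triflate and amine; O-silylation is strongly preferred over C-silylation because it creates the aromatic furan, the excess amine keeps the medium basic so the aryl MOM acetals are not ionised, and the TBS ether turns the autoxidisable ketone into a storable, electron-rich enol ether that tolerates tert-butoxide at low temperature.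

Step 7
Reactants: 8 tert-butyl({6-methoxy-4-(methoxymethoxy)-2-[4-methoxy-2,5-bis(methoxymethoxy)phenyl]-1-benzofuran-3-yl}oxy)dimethylsilane; 9 bromoform
Product: 12 3-bromo-7-methoxy-5-(methoxymethoxy)-2-[4-methoxy-2,5-bis(methoxymethoxy)phenyl]-4H-chromen-4-one, via dibromocyclopropane adduct 10 (not isolated), via 4-silyloxybenzopyrylium bromide 11 (not isolated)
Conditions: KOtBu (solid, in portions), hexane–toluene, −30 °C → rt, Ar; aqueous work-up
Reagents that add atoms: none
Why: Proposed new method: dibromocarbene, released from bromoform by tert-butoxide, should add to the C2=C3 bond of 8 to give the gem-dibromocyclopropane 10, whose endo bromide ionises with disrotatory two-electron opening of the ring-fusion bond (cyclopropyl to allyl cation) to the aromatic 4-silyloxybenzopyrylium 11; bromide then takes silicon from oxygen (the silyl bromide is hydrolysed on work-up) and leaves the C4 carbonyl of 12. The closest known reaction types are the dihalocarbene ring expansion of cyclic silyl enol ethers to 2-halo-enones and the Ciamician–Dennstedt expansion of indoles and benzofurans, which have not been combined on a 3-silyloxybenzofuran. The pyranone ring is not closed by a cyclisation but arises by ring expansion: the former furan C2–C3 bond is exchanged for C2–C(Br) and C(Br)–C4 in the electrocyclic opening. The two stereocentres of 10 are transient and none remains in 12. The step needs chemoselectivity for the enol double bond over the two electron-rich arenes and the acetal C–H bonds, and cleavage of the shared bond and not an exocyclic one. Both are secured by the substrate: C2 carries the ring oxygen and C3 the silyloxy group, so this is the most nucleophilic π bond for an electrophilic carbene, and the same oxygens stabilise the cation developing at C2 and C4, while aromatisation to the pyrylium and irreversible loss of silicon pull the sequence forward. The prenyl group is absent at this stage, so no second electron-rich alkene competes.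

Step 8
Reactants: 12 3-bromo-7-methoxy-5-(methoxymethoxy)-2-[4-methoxy-2,5-bis(methoxymethoxy)phenyl]-4H-chromen-4-one; 13 tributyl(3-methylbut-2-en-1-yl)stannane
Product: 14 7-methoxy-5-(methoxymethoxy)-2-[4-methoxy-2,5-bis(methoxymethoxy)phenyl]-3-(3-methylbut-2-en-1-yl)-4H-chromen-4-one
Conditions: Pd(PPh3)4 (cat.), DMF, 90 °C, Ar
Reagents that add atoms: none
Why: Stille coupling: oxidative addition of zerovalent palladium into the C3–Br bond of the α-bromo enone is facile, the allylic stannane transmetalates without base, and reductive elimination at the less hindered primary terminus of the allyl ligand should give the linear prenyl group; MOM ethers and the chromone are inert to these neutral conditions.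

Step 9
Reactants: 14 7-methoxy-5-(methoxymethoxy)-2-[4-methoxy-2,5-bis(methoxymethoxy)phenyl]-3-(3-methylbut-2-en-1-yl)-4H-chromen-4-one
Product: 15 Artoindonesianin Q, 2-(2,5-dihydroxy-4-methoxyphenyl)-5-hydroxy-7-methoxy-3-(3-methylbut-2-en-1-yl)-4H-chromen-4-one
Conditions: HCl (3 M aq.), MeOH, 45 °C, Ar
Reagents that add atoms: none
Why: Acid-catalysed acetal solvolysis (MOM cleavage) of all three ethers, the chelated O5 ether first; dilute acid at moderate temperature is the usual way to unmask prenylated polyphenols without hydrating the trisubstituted alkene, and exclusion of air protects the liberated hydroquinone.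

## Compound list

1 | 2-methoxybenzene-1,4-diol (2-methoxyhydroquinone) | COc1cc(O)ccc1O | starting material
2 | 2-methoxy-1,4-bis(methoxymethoxy)benzene | COCOc1ccc(OCOC)c(OC)c1 | intermediate
3 | 1-bromo-4-methoxy-2,5-bis(methoxymethoxy)benzene | COCOc1cc(OC)c(OCOC)cc1Br | intermediate
4 | 4,6-dimethoxy-1-benzofuran-3(2H)-one | COc1cc(OC)c2c(c1)OCC2=O | starting material
5 | 4-hydroxy-6-methoxy-1-benzofuran-3(2H)-one | COc1cc(O)c2c(c1)OCC2=O | intermediate
6 | 6-methoxy-4-(methoxymethoxy)-1-benzofuran-3(2H)-one | COCOc1cc(OC)cc2OCC(=O)c12 | intermediate
7 | 6-methoxy-4-(methoxymethoxy)-2-[4-methoxy-2,5-bis(methoxymethoxy)phenyl]-1-benzofuran-3(2H)-one (racemic at C2) | COCOc1cc(OC)cc2OC(c3cc(OCOC)c(OC)cc3OCOC)C(=O)c12 | intermediate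
8 | tert-butyl({6-methoxy-4-(methoxymethoxy)-2-[4-methoxy-2,5-bis(methoxymethoxy)phenyl]-1-benzofuran-3-yl}oxy)dimethylsilane | COCOc1cc(OC)cc2oc(-c3cc(OCOC)c(OC)cc3OCOC)c(O[Si](C)(C)C(C)(C)C)c12 | intermediate
9 | bromoform (tribromomethane) | BrC(Br)Br | starting material
10 | dibromocyclopropane adduct of 8: 1,1-dibromo-6b-(tert-butyldimethylsilyloxy)-4-methoxy-6-(methoxymethoxy)-1a-[4-methoxy-2,5-bis(methoxymethoxy)phenyl]-1a,6b-dihydro-1H-cyclopropa[b][1]benzofuran (racemic, cis-fused; not isolated) | COCOc1cc(OC)cc2OC3(c4cc(OCOC)c(OC)cc4OCOC)C(Br)(Br)C3(O[Si](C)(C)C(C)(C)C)c12 | intermediate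
11 | 3-bromo-4-(tert-butyldimethylsilyloxy)-7-methoxy-5-(methoxymethoxy)-2-[4-methoxy-2,5-bis(methoxymethoxy)phenyl]chromenylium bromide (not isolated) | COCOc1cc(OC)cc2[o+]c(-c3cc(OCOC)c(OC)cc3OCOC)c(Br)c(O[Si](C)(C)C(C)(C)C)c12.[Br-] | intermediate
12 | 3-bromo-7-methoxy-5-(methoxymethoxy)-2-[4-methoxy-2,5-bis(methoxymethoxy)phenyl]-4H-chromen-4-one | COCOc1cc(OC)cc2oc(-c3cc(OCOC)c(OC)cc3OCOC)c(Br)c(=O)c12 | intermediate
13 | tributyl(3-methylbut-2-en-1-yl)stannane | CCCC[Sn](CCCC)(CCCC)CC=C(C)C | starting material
14 | 7-methoxy-5-(methoxymethoxy)-2-[4-methoxy-2,5-bis(methoxymethoxy)phenyl]-3-(3-methylbut-2-en-1-yl)-4H-chromen-4-one | COCOc1cc(OC)cc2oc(-c3cc(OCOC)c(OC)cc3OCOC)c(CC=C(C)C)c(=O)c12 | intermediate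
15 | Artoindonesianin Q, 2-(2,5-dihydroxy-4-methoxyphenyl)-5-hydroxy-7-methoxy-3-(3-methylbut-2-en-1-yl)-4H-chromen-4-one | COc1cc(O)c2c(=O)c(CC=C(C)C)c(-c3cc(O)c(OC)cc3O)oc2c1 | target

## Step count and least certain steps

Total step count: 9. Longest linear sequence: 7 steps (steps 3–9 from 4; equally steps 1, 2, 5–9 from 1).

Step 7 (key step, proposed new method).
- What may go wrong: tert-butoxide may remove the silyl group before the carbene arrives, after which the enolate would be alkylated at C2 and no ring expansion would follow. The tetrasubstituted, doubly flanked double bond may react too slowly, so the carbene is consumed by tert-butoxide and tert-butanol. Excess base may add to C2 of the product chromone and open it.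
- Fallback, known chemistry throughout, from 3 back to 14: Sonogashira coupling of 3 with ethynyltrimethylsilane (PdCl2(PPh3)2, CuI, Et3N) would give {[4-methoxy-2,5-bis(methoxymethoxy)phenyl]ethynyl}trimethylsilane F1, desilylated with K2CO3 in methanol to 1-ethynyl-4-methoxy-2,5-bis(methoxymethoxy)benzene F2. Acyl Sonogashira coupling of F2 with commercial 2,4,6-trimethoxybenzoyl chloride would give 3-[4-methoxy-2,5-bis(methoxymethoxy)phenyl]-1-(2,4,6-trimethoxyphenyl)prop-2-yn-1-one F3. ICl in CH2Cl2 at −78 °C, the established iodocyclisation of ortho-methoxyaryl ynones, should close the pyranone with loss of one O-methyl group and place iodine on C3, giving 3-iodo-5,7-dimethoxy-2-[4-methoxy-2,5-bis(methoxymethoxy)phenyl]-4H-chromen-4-one F4. Because F4 has a methyl on O5, BCl3 (methanol quench) is used at this point, before any prenyl group exists; it removes the chelated methyl and both MOM groups to give 2-(2,5-dihydroxy-4-methoxyphenyl)-5-hydroxy-3-iodo-7-methoxy-4H-chromen-4-one F5. Re-protection (MOMCl, NaH, DMF) gives 3-iodo-7-methoxy-5-(methoxymethoxy)-2-[4-methoxy-2,5-bis(methoxymethoxy)phenyl]-4H-chromen-4-one F6, and Stille coupling of F6 with 13 under the conditions of step 8 gives 14.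

Step 5 (α-arylation).
- What may go wrong: base-induced self-condensation of the benzofuranone, slow oxidative addition of the electron-rich ortho-substituted bromide, and autoxidation of the product enolate at C2 during handling.
- Fallback, from 6 back to 8: silylation of 6 (TBSOTf, Et3N) would give tert-butyl{[6-methoxy-4-(methoxymethoxy)-1-benzofuran-3-yl]oxy}dimethylsilane F7. Iridium-catalysed C–H borylation at C2, the most reactive C–H bond of a benzofuran ([Ir(OMe)(cod)]2, 4,4'-di-tert-butyl-2,2'-bipyridine, B2pin2), would give tert-butyl{[6-methoxy-4-(methoxymethoxy)-2-(4,4,5,5-tetramethyl-1,3,2-dioxaborolan-2-yl)-1-benzofuran-3-yl]oxy}dimethylsilane F8. Suzuki coupling of F8 with 3 (Pd(OAc)2, SPhos, K3PO4, toluene–water) gives 8 directly and bypasses the ketone 7.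

Step 8 (Stille prenylation).
- What may go wrong: transfer of the allylic group with transposition, so that C3 bonds to the tertiary carbon, and sluggish coupling at the crowded C3 with competing protodestannylation.
- Fallback, from 12 back to 14: Stille coupling of 12 with allyltributylstannane (Pd(PPh3)4), for which transposition is without consequence, would give 7-methoxy-5-(methoxymethoxy)-2-[4-methoxy-2,5-bis(methoxymethoxy)phenyl]-3-(prop-2-en-1-yl)-4H-chromen-4-one F9. Cross-metathesis of F9 with 2-methylbut-2-ene (second-generation Grubbs catalyst, RuCl2(H2IMes)(PCy3)(=CHPh), 40 °C) converts the allyl into the prenyl group of 14.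

Step 9 (global MOM removal).
- What may go wrong: acid-mediated hydration of the prenyl double bond, or its capture by the C4 carbonyl oxygen or the freed 2'-hydroxyl, before the two unchelated ring B acetals are gone; and air oxidation of the freed hydroquinone.
- Fallback, from 12 to 15: the acid step is moved ahead of the prenylation. HCl in methanol on 12 would give 3-bromo-2-(2,5-dihydroxy-4-methoxyphenyl)-5-hydroxy-7-methoxy-4H-chromen-4-one F10. Acetylation (Ac2O, pyridine) gives 2-[2,5-bis(acetyloxy)-4-methoxyphenyl]-3-bromo-7-methoxy-4-oxo-4H-chromen-5-yl acetate F11. Stille coupling of F11 with 13 (Pd(PPh3)4, DMF) gives 2-[2,5-bis(acetyloxy)-4-methoxyphenyl]-7-methoxy-3-(3-methylbut-2-en-1-yl)-4-oxo-4H-chromen-5-yl acetate F12. Methanolysis of F12 (K2CO3, degassed MeOH, 0 °C, Ar, acidic quench) frees the three phenols without acid and gives 15.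

## Further compounds

F1 | step 7 | {[4-methoxy-2,5-bis(methoxymethoxy)phenyl]ethynyl}trimethylsilane | COCOc1cc(OC)c(OCOC)cc1C#C[Si](C)(C)C
F2 | step 7 | 1-ethynyl-4-methoxy-2,5-bis(methoxymethoxy)benzene | COCOc1cc(OC)c(OCOC)cc1C#C
F3 | step 7 | 3-[4-methoxy-2,5-bis(methoxymethoxy)phenyl]-1-(2,4,6-trimethoxyphenyl)prop-2-yn-1-one | COc1cc(OC)c(C(=O)C#Cc2cc(OCOC)c(OC)cc2OCOC)c(OC)c1
F4 | step 7 | 3-iodo-5,7-dimethoxy-2-[4-methoxy-2,5-bis(methoxymethoxy)phenyl]-4H-chromen-4-one | COc1cc(OC)c2c(=O)c(I)c(-c3cc(OCOC)c(OC)cc3OCOC)oc2c1
F5 | step 7 | 2-(2,5-dihydroxy-4-methoxyphenyl)-5-hydroxy-3-iodo-7-methoxy-4H-chromen-4-one | COc1cc(O)c2c(=O)c(I)c(-c3cc(O)c(OC)cc3O)oc2c1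
F6 | step 7 | 3-iodo-7-methoxy-5-(methoxymethoxy)-2-[4-methoxy-2,5-bis(methoxymethoxy)phenyl]-4H-chromen-4-one | COCOc1cc(OC)cc2oc(-c3cc(OCOC)c(OC)cc3OCOC)c(I)c(=O)c12
F7 | step 5 | tert-butyl{[6-methoxy-4-(methoxymethoxy)-1-benzofuran-3-yl]oxy}dimethylsilane | COCOc1cc(OC)cc2occ(O[Si](C)(C)C(C)(C)C)c12
F8 | step 5 | tert-butyl{[6-methoxy-4-(methoxymethoxy)-2-(4,4,5,5-tetramethyl-1,3,2-dioxaborolan-2-yl)-1-benzofuran-3-yl]oxy}dimethylsilane | COCOc1cc(OC)cc2oc(B3OC(C)(C)C(C)(C)O3)c(O[Si](C)(C)C(C)(C)C)c12
F9 | step 8 | 7-methoxy-5-(methoxymethoxy)-2-[4-methoxy-2,5-bis(methoxymethoxy)phenyl]-3-(prop-2-en-1-yl)-4H-chromen-4-one | COCOc1cc(OC)cc2oc(-c3cc(OCOC)c(OC)cc3OCOC)c(CC=C)c(=O)c12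
F10 | step 9 | 3-bromo-2-(2,5-dihydroxy-4-methoxyphenyl)-5-hydroxy-7-methoxy-4H-chromen-4-one | COc1cc(O)c2c(=O)c(Br)c(-c3cc(O)c(OC)cc3O)oc2c1
F11 | step 9 | 2-[2,5-bis(acetyloxy)-4-methoxyphenyl]-3-bromo-7-methoxy-4-oxo-4H-chromen-5-yl acetate | COc1cc(OC(C)=O)c2c(=O)c(Br)c(-c3cc(OC(C)=O)c(OC)cc3OC(C)=O)oc2c1
F12 | step 9 | 2-[2,5-bis(acetyloxy)-4-methoxyphenyl]-7-methoxy-3-(3-methylbut-2-en-1-yl)-4-oxo-4H-chromen-5-yl acetate | COc1cc(OC(C)=O)c2c(=O)c(CC=C(C)C)c(-c3cc(OC(C)=O)c(OC)cc3OC(C)=O)oc2c1
A1 | alternative 1 | 2-[2,5-bis(benzyloxy)-4-methoxyphenyl]-5,7-dihydroxy-3-(3-methylbut-2-enyl)chromen-4-one | Oc1cc(O)c2c(=O)c(CC=C(C)C)c(-c3cc(OCc4ccccc4)c(OC)cc3OCc3ccccc3)oc2c1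
A2 | alternative 1 | ethyl 2-[2,5-bis(benzyloxy)-4-methoxybenzoyl]-5-methylhex-4-enoate | CCOC(=O)C(CC=C(C)C)C(=O)c1cc(OCc2ccccc2)c(OC)cc1OCc1ccccc1
A3 | alternative 1 | phloroglucinol (benzene-1,3,5-triol) | Oc1cc(O)cc(O)c1
A4 | alternative 2 | 2-(2,5-dihydroxy-4-methoxyphenyl)-5,7-dimethoxy-3-(3-methylbut-2-enyl)chromen-4-one | COc1cc(OC)c2c(=O)c(CC=C(C)C)c(-c3cc(O)c(OC)cc3O)oc2c1
A5 | alternative 2 | 2-ethynyl-5,7-dimethoxy-3-(3-methylbut-2-enyl)chromen-4-one | COc1cc(OC)c2c(=O)c(CC=C(C)C)c(C#C)oc2c1
A6 | alternative 2 | tert-butyl[(4-methoxyfuran-2-yl)oxy]dimethylsilane | COc1coc(O[Si](C)(C)C(C)(C)C)c1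
A7 | alternative 3 | 5-hydroxy-7-methoxy-2-[4-methoxy-2,5-bis(prop-2-enyloxy)phenyl]-3-(3-methylbut-2-enyl)chromen-4-one | COc1cc(O)c2c(=O)c(CC=C(C)C)c(-c3cc(OCC=C)c(OC)cc3OCC=C)oc2c1
A8 | alternative 3 | 6-(diazoacetyl)-2-[4-methoxy-2,5-bis(prop-2-enyloxy)phenyl]-3-(3-methylbut-2-enyl)pyran-4-one | [N-]=[N+]=CC(=O)c1cc(=O)c(CC=C(C)C)c(-c2cc(OCC=C)c(OC)cc2OCC=C)o1
A9 | alternative 3 | methoxyacetylene (methoxyethyne) | COC#C
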